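(The runs stem from a simulated flask for substances that don't exist, noise included.)

In the early minutes of Thursday's run the left-handed substrate goes quickly: 34.7% of the racemate charged is left of it at 1.00 min and 9.6% at 12.0 min, while the right-handed substrate still stands at 44.3%.

all flasks: left-handed substrate 20 mM; right-handed substrate 20 mM; added ligand 7.3 mM
- Thursday's: reagent 30 mM; free catalyst 3.9 mM; run made earlier
- flask: reagent 30.0 mM; free catalyst 2.6 mM; time 2.0 h

Thursday's run (percent of the left-handed substrate and right-handed substrate together charged)

| time / min | right-handed substrate / % | left-handed substrate / % |
|---|---|---|
| 1.00 | 47.9 | 34.7 |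
| 3.00 | 48.5 | 24.1 |
| 6.00 | 46.0 | 17.7 |
| 8.00 | 46.4 | 14.7 |
| 12.0 | 44.3 | 9.6 |

(readings scatter by 1 percentage point)

- free catalyst is single-handed; left-handed substrate and right-handed substrate are mirror images of each other, charged as a racemate, each of them at the stated concentration
- steps that have been proposed: free catalyst + added ligand <-> idle complex; reagent + free catalyst + left-handed substrate -> free catalyst + left-handed product; 2 free catalyst -> spent catalyst A; reagent + free catalyst + right-handed substrate -> free catalyst + right-handed product; reagent + free catalyst -> spent catalyst B
- no earlier run changes the charge of free catalyst; that part of a forecast is a guess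

- whether the excess of right-handed substrate over left-handed substrate among what is left of the two reaches 80% by 2.0 h (yes / no)
- the highest excess of right-handed substrate over left-handed substrate among what is left of the two up to 2.0 h

Carry one quantity, the selectivity factor: the logarithm of the fall of [left-handed substrate] from its half share, divided by the same logarithm for [right-handed substrate]. Thursday's last reading gives 13.6, with the scatter of a reading. Both proposed product steps use the same reagent and the same free catalyst, so a weakening catalyst slows both alike.

For 80% in the new flask, [left-handed substrate]/[right-handed substrate] must fall to 0.111. With this factor, that means 42.0% of right-handed substrate and 4.67% of left-handed substrate. The bill is 21.3 mM of reagent, less than the 30.0 mM charged.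

Can the catalyst pay it? Two chemists differ. On Thursday the logarithmic loss of left-handed substrate ran at 0.365 min⁻¹ in the first minute and 0.107 min⁻¹ in the last stretch. The first chemist calls the later pace steady, scales it to 2.6 mM of free catalyst, and gets 33.4 min, shorter than 2.0 h. The second sees a fall of 3.41 times, a catalyst that pairs off and dies, and a stall short of the mark.

No earlier run changes the catalyst charge, so this is a guess. I commit to yes, and to no top.

The forecast says yes, with a top of 89% between 70% and 99%, “stalling somewhere near 90%”.

The simulation gives yes, with a top of 84.2%, and passes 80% at 1.21 h, later than the first chemist's time.

    free catalyst + added ligand ⇌ idle complex (K = 95.0 M⁻¹, k = 0.930 M⁻¹ s⁻¹)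
    reagent + free catalyst + left-handed substrate → free catalyst + left-handed product (k = 85.0 M⁻² s⁻¹)
    2 free catalyst → spent catalyst A (k = 0.790 M⁻¹ s⁻¹)
    reagent + free catalyst + right-handed substrate → free catalyst + right-handed product (k = 5.00 M⁻² s⁻¹)
    reagent + free catalyst → spent catalyst B (k = 0.0110 M⁻¹ s⁻¹)

The second chemist's dying catalyst shows in this flask, though the excess still passes the mark: at 2.00 h spent catalyst A is 80.2% and free catalyst 4.01% of the catalyst charged. Applied to the 3.67% of left-handed substrate at that time, the selectivity factor gives 41.3% of right-handed substrate, where the flask holds 42.9%.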